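The runs are simulated with constants of no real substance, noise included.

Amounts of intermediate A and target read at two times give two rates over the same stretch, and their quotient needs no clock.

| setting | birch | alder | flask |
|---|---|---|---|
| solid substrate | 0.11 M | 0.11 M | 0.11 M |
| partner | 1.8 equiv | 0.90 equiv | 1.80 equiv |
| second reagent | 0.60 equiv | 0.60 equiv | 0.600 equiv |
| third reagent | 0.70 equiv | 0.70 equiv | 0.700 equiv |
| remark | the very flask that is asked about, followed so far | run made earlier |  |
| time |  |  | 12 h |

| run | time / h | intermediate A / % | target / % | solid substrate / % |
|---|---|---|---|---|
| birch | 0.833 | 10.2 | 1.3 | 70.3 |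
| birch | 1.50 | 14.8 | 5.3 | 51.7 |
| birch | 3.00 | 19.4 | 20.5 | 24.8 |
| birch | 6.00 | 18.1 | 40.2 | 0 |
| alder | 0.833 | 6.4 | 0.1 | 71.0 |
| alder | 2.00 | 9.4 | 6.9 | 49.8 |
| alder | 4.00 | 9.5 | 17.9 | 30.7 |
| alder | 8.00 | 5.6 | 30.9 | 19.6 |

(standard deviation of a reading: 0.5 percentage points)

* time, not beyond 12 h, at which the flask holds most intermediate A
* the amount of intermediate A, in percent of the solid substrate charged, at that time

- solid substrate is a solid; its amount is given per volume of the solution
- at the start none of the solid substrate is in solution

For the birch flask, which is the flask asked about, take the gain of intermediate A plus target as what is made, and the gain of target as what is passed on. Their quotient is the gain ratio g, a formation-to-consumption ratio: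

g = (Δc(intermediate A) + Δc(target)) / Δc(target)

As long as target gains, intermediate A climbs while g stands above 1, and you look for the peak where g crosses it.

0.833 h to 1.50 h: g = 2.15
1.50 h to 3.00 h: g = 1.30
3.00 h to 6.00 h: g = 0.934

As read in birch, between the first two stretches the rate of passing on grows by a factor 1.69. As read in birch, between the last two the rate of making drops by a factor 2.15. The value you carry is the gain ratio of the last stretch. As read across that stretch, birch loses on average 0.0660 of a point of intermediate A per point of target gained. Placing each g at the middle of its stretch and interpolating, my own estimate of the crossing in birch falls at 4.10 h, later than the time the forecast gives.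

The forecast gives 3.8 h (from 3 h to 4.8 h) and 20.2% (from 19.4% to 21.5%): “The maximum is therefore a flat peak near 3.5–4 h, at about 20%.”

The flask gives 20.2% at 3.25 h.

    solid substrate ⇌ starting material, rate k1*(cs1 - [starting material]) while solid is left; crystals form when [starting material] > cs1 (solubility = 0.0500 M, k = 1.06 /h)
    starting material + partner → intermediate A (k = 8.37 /M/h)
    third reagent + intermediate B → target (k = 48.2 /M/h)
    second reagent + intermediate A → intermediate B (k = 11.5 /M/h)
    partner ⇌ dormant form (K = 9.73, k = 0.419 /h)

Reckoned as before, the flask's g from 6.00 h to 12.0 h is 0.979, beside the 0.934 read across the stretch before it, and over the whole run to 12.0 h it is 1.33. The neighbour charged with 0.028 M of solid substrate, on the same equivalents, reaches a larger whole-run g than the flask, 1.63, and its intermediate A, after a best of 29.2%, ends at 20.1% beside 32.1% of target.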